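The benzene ring (C1–C6) is cut at C3–C4, C1–C2 and C1–C6 into a three-carbon alkenyl carbene, a terminal alkyne and one carbonyl ligand. The feature exploited is the 4-methoxyphenol pattern. C1–OH lies between C2 (tricosyl) and C6 (OMe), and C4–OMe is para to it. A single chromium-templated [3+2+1] benzannulation builds the ring and places all four substituents. It leaves the phenol free beside two methyl ethers, so no protecting group is needed. The precursors are the (E)-β-methoxyvinyl(methoxy)carbene pentacarbonylchromium complex, made by adding methanol to a silylalkynyl carbene complex, and pentacos-1-yne, made from 1-tetracosanol.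

Key step: step 5

Remark on the chemistry: the target has no stereocentre and no stereogenic axis, so it is achiral and no enantiomer has to be selected. The only stereodescriptor in the route, the E double bond of 7, disappears on aromatisation.
Remark on notation: Cr–CO bonds are written Cr=C=O, and the η6 complex 11 is written as arene and Cr(CO)3 joined by a dot.

Step 1
Reactants: 1 chromium hexacarbonyl; 2 ethynyltrimethylsilane
Product: 5 pentacarbonyl[1-methoxy-3-(trimethylsilyl)prop-2-yn-1-ylidene]chromium(0), via lithium (trimethylsilyl)acetylide 3 (not isolated), via lithium acylchromate 4 (not isolated)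
Conditions: n-BuLi, THF, −78 °C; Cr(CO)6, −78 °C → rt; evaporate; MeOTf, CH2Cl2, 0 °C
Reagents that add atoms: methyl trifluoromethanesulfonate, COS(=O)(=O)C(F)(F)F
Why: Fischer carbene synthesis, in which the acetylide adds to a CO ligand and O-methylation of the acylmetalate by the hard electrophile fixes the methoxycarbene, while the silyl cap keeps the alkynyl complex stable enough to purify.

Step 2
Reactants: 5 pentacarbonyl[1-methoxy-3-(trimethylsilyl)prop-2-yn-1-ylidene]chromium(0)
Product: 7 pentacarbonyl[(2E)-1,3-dimethoxyprop-2-en-1-ylidene]chromium(0), via ethynyl(methoxy)carbene complex 6 (not isolated)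
Conditions: MeOH (3 equiv), NaOMe (10 mol %), THF, −30 °C → rt
Reagents that add atoms: methanol, CO
Why: Michael-type addition of an alcohol to an alkynyl Fischer carbene complex, in which methoxide first removes the silyl group from the strongly acceptor-substituted alkyne, methanol then adds to the β-carbon, alkoxy exchange at the carbene carbon is degenerate, and reversible addition should settle on the less crowded E push–pull alkene.

Step 3
Reactants: 8 1-tetracosanol
Product: 9 tetracosanal
Conditions: IBX (2 equiv), EtOAc, 80 °C; filter
Reagents that add atoms: none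
Why: IBX oxidation of a primary alcohol stops at the aldehyde, and refluxing ethyl acetate keeps the waxy C24 alcohol dissolved while the reagent and its reduced form stay insoluble and are filtered off.

Step 4
Reactants: 9 tetracosanal
Product: 10 pentacos-1-yne
Conditions: Ohira–Bestmann reagent (1.3 equiv), K2CO3 (2 equiv), THF/MeOH 2:1, rt → 35 °C
Reagents that add atoms: dimethyl (1-diazo-2-oxopropyl)phosphonate, COP(=O)(OC)C(=[N+]=[N-])C(C)=O
Why: Ohira–Bestmann variant of the Seyferth–Gilbert homologation, in which methanolysis frees the diazomethylphosphonate anion, its Horner–Wadsworth–Emmons-type reaction with 9 and loss of N2 give an alkylidene carbene, and a 1,2-hydrogen shift delivers the terminal alkyne with exactly one added carbon (C24 to C25).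

Step 5
Reactants: 7 pentacarbonyl[(2E)-1,3-dimethoxyprop-2-en-1-ylidene]chromium(0) (1.3 equiv); 10 pentacos-1-yne
Product: 12 2,4-dimethoxy-6-tricosylphenol, via arene tricarbonylchromium complex 11 (not isolated)
Conditions: toluene (0.3 M, degassed), Ar, 60–70 °C; then air, Et2O, daylight, rt; filter through Celite/silica
Reagents that add atoms: none
Why: Dötz benzannulation of an alkenyl(alkoxy)carbene chromium complex with a terminal alkyne: thermal loss of a cis-CO from 7 opens a site for 10, which inserts into Cr=C so that the alkyne CH bonds to the former carbene carbon (C3–C4). Migration of a CO ligand onto the chain-bearing carbon (C1–C2) then gives a chromium-bound dienylketene. The single new ring is closed by 6π electrocyclisation of that ketene, with ketene carbon C1 bonding to the β-methoxyvinyl carbon C6, and enolisation of the cyclohexadienone gives the phenol as its Cr(CO)3 complex 11. The regioselectivity needed comes from the steric contrast of H against C23H47 on the alkyne, which keeps the chain away from the carbene methoxy group and therefore next to C1–OH. The chemoselectivity needed, CO uptake rather than five-membered-ring formation, is supported by the chromium/alkoxy/alkenyl combination, a non-donor solvent and high concentration, since the β-oxygen is a much weaker donor than the amino groups that divert such complexes. No stereocentre is created, and brief aeration should strip the labile Cr(CO)3 unit without oxidising the electron-rich phenol.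

Compound list
1 | chromium hexacarbonyl | O=C=[Cr](=C=O)(=C=O)(=C=O)(=C=O)=C=O | starting material
2 | ethynyltrimethylsilane | C#C[Si](C)(C)C | starting material
3 | lithium (trimethylsilyl)acetylide | [Li]C#C[Si](C)(C)C | intermediate
4 | lithium pentacarbonyl[1-oxido-3-(trimethylsilyl)prop-2-yn-1-ylidene]chromate | [Li+].[O-]C(C#C[Si](C)(C)C)=[Cr](=C=O)(=C=O)(=C=O)(=C=O)=C=O | intermediate
5 | pentacarbonyl[1-methoxy-3-(trimethylsilyl)prop-2-yn-1-ylidene]chromium(0) | COC(C#C[Si](C)(C)C)=[Cr](=C=O)(=C=O)(=C=O)(=C=O)=C=O | intermediate
6 | pentacarbonyl(1-methoxyprop-2-yn-1-ylidene)chromium(0) | COC(C#C)=[Cr](=C=O)(=C=O)(=C=O)(=C=O)=C=O | intermediate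
7 | pentacarbonyl[(2E)-1,3-dimethoxyprop-2-en-1-ylidene]chromium(0) | CO/C=C/C(OC)=[Cr](=C=O)(=C=O)(=C=O)(=C=O)=C=O | intermediate
8 | 1-tetracosanol | CCCCCCCCCCCCCCCCCCCCCCCCO | starting material
9 | tetracosanal | CCCCCCCCCCCCCCCCCCCCCCCC=O | intermediate
10 | pentacos-1-yne | CCCCCCCCCCCCCCCCCCCCCCCC#C | intermediate
11 | tricarbonyl(η6-2,4-dimethoxy-6-tricosylphenol)chromium(0) | CCCCCCCCCCCCCCCCCCCCCCCc1cc(OC)cc(OC)c1O.O=C=[Cr](=C=O)=C=O | intermediate
12 | 2,4-dimethoxy-6-tricosylphenol (achiral) | CCCCCCCCCCCCCCCCCCCCCCCc1cc(OC)cc(OC)c1O | target

Total step count: 5. Longest linear sequence: 3 steps (either two-step arm plus step 5).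

Steps most likely to fail

Step 5. The β-oxygen donor may slow CO dissociation. It may also let the vinylcarbene intermediate close before CO migrates, which leads into the five-membered-ring manifold, and the terminal alkyne may be consumed by chain growth at the metal.

The fallback gives up the carbene chemistry and builds the ring by classical condensation, with the hydroxyl group introduced last. It sets out from 9 and comes back at 12.
- Wittig olefination of 9 with 1-(triphenylphosphoranylidene)propan-2-one should give (E)-heptacos-3-en-2-one F1.
- Tandem Michael addition and Dieckmann-type cyclisation with dimethyl malonate and NaOMe should give methyl 2,4-dioxo-6-tricosylcyclohexane-1-carboxylate F2.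
- Saponification and acidic decarboxylation lead to 5-tricosylcyclohexane-1,3-dione F3.
- Iodine in refluxing methanol aromatises and etherifies this to 1,3-dimethoxy-5-tricosylbenzene F4.
- Vilsmeier–Haack formylation at the position ortho to one methoxy group and para to the other gives 2,4-dimethoxy-6-tricosylbenzaldehyde F5.
- Baeyer–Villiger oxidation with mCPBA gives 2,4-dimethoxy-6-tricosylphenyl formate F6, and K2CO3/MeOH releases 12.

Step 2. A second methanol may add to the push–pull alkene, or the transient unprotected ethynyl complex may break down before it is trapped.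

The fallback reverses the polarity of carbene assembly by pairing a nucleophilic metal with an electrophilic acyl partner, and it bypasses steps 1 and 2. It sets out from 1 and comes back at 7.
- Reduction of 1 with sodium naphthalenide in THF at −78 °C gives disodium pentacarbonylchromate F7.
- Acylation with purchased (E)-3-methoxyacryloyl chloride gives sodium pentacarbonyl[(2E)-3-methoxy-1-oxidoprop-2-en-1-ylidene]chromate F8.
- O-methylation with Me3OBF4 in CH2Cl2 gives 7.

Step 4. The poorly dissolved waxy aldehyde may react slowly in the methanolic medium, which leaves time for base-mediated self-condensation.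

The fallback is a Corey–Fuchs sequence run entirely in aprotic solvents. It sets out from 9 and comes back at 10.
- CBr4/PPh3 in CH2Cl2 converts 9 into 1,1-dibromopentacos-1-ene F9.
- n-BuLi (2.2 equiv) in THF brings about bromine–lithium exchange and Fritsch–Buttenberg–Wiechell rearrangement to pentacos-1-yn-1-yllithium F10.
- A water quench gives 10.

Further compounds
F1 | step 5 | (E)-heptacos-3-en-2-one | CCCCCCCCCCCCCCCCCCCCCCC/C=C/C(C)=O
F2 | step 5 | methyl 2,4-dioxo-6-tricosylcyclohexane-1-carboxylate (racemic, enolisable) | CCCCCCCCCCCCCCCCCCCCCCCC1CC(=O)CC(=O)C1C(=O)OC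
F3 | step 5 | 5-tricosylcyclohexane-1,3-dione | CCCCCCCCCCCCCCCCCCCCCCCC1CC(=O)CC(=O)C1
F4 | step 5 | 1,3-dimethoxy-5-tricosylbenzene | CCCCCCCCCCCCCCCCCCCCCCCc1cc(OC)cc(OC)c1
F5 | step 5 | 2,4-dimethoxy-6-tricosylbenzaldehyde | CCCCCCCCCCCCCCCCCCCCCCCc1cc(OC)cc(OC)c1C=O
F6 | step 5 | 2,4-dimethoxy-6-tricosylphenyl formate | CCCCCCCCCCCCCCCCCCCCCCCc1cc(OC)cc(OC)c1OC=O
F7 | step 2 | disodium pentacarbonylchromate | [Na+].[Na+].O=C=[Cr-2](=C=O)(=C=O)(=C=O)=C=O
F8 | step 2 | sodium pentacarbonyl[(2E)-3-methoxy-1-oxidoprop-2-en-1-ylidene]chromate | [Na+].CO/C=C/C([O-])=[Cr](=C=O)(=C=O)(=C=O)(=C=O)=C=O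
F9 | step 4 | 1,1-dibromopentacos-1-ene | CCCCCCCCCCCCCCCCCCCCCCCC=C(Br)Br
F10 | step 4 | pentacos-1-yn-1-yllithium | CCCCCCCCCCCCCCCCCCCCCCCC#C[Li]
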